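**Strategy.** The target is cut between the diarylmethine carbon on C6 of flavan ring A and C3 of its oxolane. That methine sits ortho to the C7 phenol, so it can be the terminus of an ortho-quinone methide, while the oxolane C3 is the β-carbon of a cyclic enol ether. The key step is an inverse-demand oxa-Diels–Alder reaction of this quinone methide (already carrying the C8 appendage) with a (2S,3S)-2,3-dihydrofuran, followed in the same flask by silane opening of the temporary aryl ketal; it forms the strategic bond and sets three stereocentres. The dihydrofuran comes from a chalcone-derived cyclopropane by Cloke–Wilson rearrangement; the C8 appendage is installed earlier by the same sequence.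

Key step: step 11

Assumption: (+)-afzelechin and 4-(benzyloxy)phenylmagnesium bromide solution are bought, and of the two pseudoenantiomeric cinchona catalysts the one that delivers the (1R,2R)-cyclopropane is used in step 3.

Remark on numbering: in the oxolane units O1, C2 carries the 2,4-dioxygenated aryl group, C3 the diarylmethine carbon, C4 the aroyl group and C5 the 4-oxygenated aryl group. Dihydrofuran 6 is numbered as a 2,3-dihydrofuran, so its C2, C3, C4 and C5 become oxolane C5, C4, C3 and C2.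

**Step 1**
Reactants: 1 1-[2,4-bis(benzyloxy)phenyl]ethan-1-one; 2 4-(benzyloxy)benzaldehyde
Product: 3 (E)-1-[2,4-bis(benzyloxy)phenyl]-3-[4-(benzyloxy)phenyl]prop-2-en-1-one
Conditions: KOH, EtOH/THF, rt
Reagents that add atoms: none
Why: Claisen–Schmidt aldol condensation of a methyl ketone with a non-enolisable aldehyde; the conjugated E-enone is the stable product.

**Step 2**
Reactants: 1 1-[2,4-bis(benzyloxy)phenyl]ethan-1-one
Product: 4 1-[2,4-bis(benzyloxy)phenyl]-2-bromoethan-1-one
Conditions: CuBr2 (2.1 equiv), EtOAc/CHCl3, reflux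
Reagents that add atoms: copper dibromide (CuBr2), Br[Cu]Br
Why: α-Bromination of an aryl methyl ketone through its copper enolate, which should brominate the methyl group in preference to the alkoxylated ring.

**Step 3**
Reactants: 3 the chalcone; 4 the bromoketone
Product: 5 {(1R,2R)-3-[4-(benzyloxy)phenyl]cyclopropane-1,2-diyl}bis{[2,4-bis(benzyloxy)phenyl]methanone}
Conditions: O-methylquinidine-type cinchona amine (20 mol%), Cs2CO3, MeCN, 60 °C, slow addition of 4
Reagents that add atoms: none
Why: Michael-initiated ring closure through a chiral ammonium ylide (catalytic asymmetric ylide cyclopropanation): the ylide from 4 adds to the β-carbon of 3 and the enolate displaces the amine in a 3-exo-tet closure; the trans-diaroyl arrangement is the stable one and, because the aryl-bearing ring carbon is not stereogenic, the catalyst only has to fix the sense at the two aroyl carbons.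

**Step 4**
Reactants: 5 the cyclopropane
Product: 6 {(2S,3S)-2-[4-(benzyloxy)phenyl]-5-[2,4-bis(benzyloxy)phenyl]-2,3-dihydrofuran-3-yl}[2,4-bis(benzyloxy)phenyl]methanone
Conditions: Sc(OTf)3 (10 mol%), CH2Cl2, 0 °C
Reagents that add atoms: none
Why: Cloke–Wilson rearrangement: the Lewis acid ionises the push–pull bond between the 4-benzyloxyphenyl carbon and one aroyl-bearing carbon, the enolate oxygen closes onto the benzylic cation trans to the remaining aroyl group, and the untouched aroyl-bearing carbon carries the absolute configuration into C3 of 6 (either aroyl group gives the same product because of the twofold pseudo-symmetry).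

**Step 5**
Reactants: 7 (+)-afzelechin
Product: 9 3,5,7,4'-tetra-O-benzylafzelechin, via 5,7,4'-tri-O-benzylafzelechin 8 (not isolated)
Conditions: BnBr, K2CO3, DMF, rt; then NaH, Bu4NI (cat.), 0 °C → rt
Reagents that add atoms: benzyl bromide, BrCc1ccccc1
Why: Williamson ether synthesis, phenols first under carbonate and the secondary alcohol afterwards under hydride, so that C2 and C3 of ring C are not exposed to strong base while the phenols are free.

**Step 6**
Reactants: 9 3,5,7,4'-tetra-O-benzylafzelechin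
Product: 10 8-formyl-3,5,7,4'-tetra-O-benzylafzelechin
Conditions: POCl3, DMF, 0 → 60 °C; then aq. NaOAc
Reagents that add atoms: N,N-dimethylformamide, CN(C)C=O; water, O
Why: Vilsmeier–Haack formylation of the only strongly activated ring; C8, next to the tied-back pyran oxygen, is less hindered than C6 between two benzyloxy groups and is the usual site of electrophilic substitution in 5,7-di-O-benzylflavan-3-ols.

**Step 7**
Reactants: 10 the 8-aldehyde
Product: 11 8-formyl-7-hydroxy-3,5,4'-tri-O-benzylafzelechin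
Conditions: MgBr2·OEt2, toluene/Et2O, 70 °C; then H2O
Reagents that add atoms: none
Why: Chelation-controlled debenzylation: magnesium bridges the formyl oxygen and O7 and bromide attacks the benzyl carbon (SN2), so only the benzyl ether ortho to the carbonyl group is cleaved.

**Step 8**
Reactants: 11 the salicylaldehyde; 12 [4-(benzyloxy)phenyl]magnesium bromide
Product: 13 8-{[4-(benzyloxy)phenyl](hydroxy)methyl}-7-hydroxy-3,5,4'-tri-O-benzylafzelechin (both carbinol epimers)
Conditions: 12 (2.5 equiv), THF, −20 → 0 °C; then H2O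
Reagents that add atoms: none
Why: Grignard addition to the aldehyde after the first equivalent has formed the phenoxide; the new carbinol centre is left uncontrolled because it becomes planar in the next step.

**Step 9**
Reactants: 13 the C8 o-hydroxybenzhydrol; 6 the dihydrofuran
Product: 16 C8-appended 7-phenol, via ring A o-quinone methide 14 (not isolated), via C8-side fused aryl ketal 15 (not isolated)
Conditions: 6 (1.5 equiv), (PhO)2P(O)OH (5 mol%), 4 Å MS, CH2Cl2, 0 °C, slow addition of 13; then Et3SiH, BF3·OEt2, −78 → −40 °C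
Reagents that add atoms: none
Why: Acid-induced dehydration to o-quinone methide 14, inverse-demand oxa-Diels–Alder reaction with the enol ether of 6 and silane reduction of the aryl ketal, under the stereocontrol detailed in step 11 (attack anti to the aroyl group, furan ring exo, hydride anti to the new C3 substituent); excess 6 and slow addition of 13 should suppress attack of the free C6 position on 14.

**Step 10**
Reactants: 16 the C8-appended 7-phenol; 2 4-(benzyloxy)benzaldehyde
Product: 18 C6 o-hydroxybenzhydrol, via benzodioxaborin 17 (not isolated)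
Conditions: PhB(OH)2, EtCO2H (cat.), toluene, 90 °C, 4 Å MS; then pinacol, THF, rt
Reagents that add atoms: none
Why: Boronate-templated ortho-hydroxyalkylation of a phenol: the phenyl boronate of the 7-OH delivers the aldehyde to the ortho carbon, C6 is the only free ortho position, and the two ketones are not touched; pinacol then releases the diol.

**Step 11**
Reactants: 18 the C6 o-hydroxybenzhydrol; 6 the dihydrofuran
Product: 21 pentadeca-O-benzyl target, via ring A o-quinone methide 19 (not isolated), via C6-side fused aryl ketal 20 (not isolated)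
Conditions: 6 (1.5 equiv), (PhO)2P(O)OH (5 mol%), 4 Å MS, CH2Cl2, 0 °C; then Et3SiH, BF3·OEt2, −78 → −40 °C
Reagents that add atoms: none
Why: Loss of water from 18 under mild acid gives the hydrogen-bonded o-quinone methide 19 (O7=C7–C6=CH–Ar), a 1-oxadiene that combines with the electron-rich C4=C5 enol ether of 6 in an inverse-electron-demand hetero-Diels–Alder reaction: C4 of 6 bonds to the methide carbon (the strategic C–C bond) and O7 to C5, giving ketal 20; BF3·OEt2 then expels the ring A phenoxide (the better leaving group, exocyclic cleavage as in aryl glycosides) and Et3SiH reduces the 2-aryloxolan-2-ylium ion. The closest known reactions are the [4+2] cycloadditions of o-quinone methides with 2,3-dihydrofurans to furo[2,3-b]chromene ketals and the silane reduction of aryl ketals used for C-aryl glycosides. The temporary dihydropyran ring closes suprafacially on both partners (cis-fused to the furan, asynchronous with C–C bonding ahead of C–O bonding) and is opened again in the reduction. Oxolane C3 is set by attack on the face of 6 anti to the adjacent aroyl group; the methine carbon is set by the E-configured quinone methide reacting with the furan ring exo and the enol-ether aryl group endo, because the 4-benzyloxyphenyl group at C2 of 6 lies on the attacked face and would collide with ring A in the ring-endo mode; oxolane C2 is set by hydride delivery anti to the new, very large C3 substituent, which gives the 2,3-cis arrangement. The step needs chemoselectivity for the enol ether (ring A of 19 has no free position left and the enol ether is by far the best nucleophile present), one of four face and orientation combinations (secured by the trans-2,3-disubstitution of 6 as described) and reduction of the ketal only (secured at −78 °C by its far easier ionisation compared with the benzylic ethers of the oxolanes and of ring C).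

**Step 12**
Reactants: 21 the pentadeca-O-benzyl target
Product: 22 CNP0225367.3
Conditions: H2 (1 atm), Pd(OH)2/C, THF/MeOH, rt
Reagents that add atoms: none
Why: Hydrogenolysis of fifteen benzyl ethers under neutral conditions, which should spare the acid-labile 2-aryloxolanes, ring C and the 2-hydroxyaryl ketones and touches no stereocentre.

**Compound list**

1 | 1-[2,4-bis(benzyloxy)phenyl]ethan-1-one | CC(=O)c1ccc(OCc2ccccc2)cc1OCc1ccccc1 | starting material
2 | 4-(benzyloxy)benzaldehyde | O=Cc1ccc(OCc2ccccc2)cc1 | starting material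
3 | (E)-1-[2,4-bis(benzyloxy)phenyl]-3-[4-(benzyloxy)phenyl]prop-2-en-1-one | O=C(/C=C/c1ccc(OCc2ccccc2)cc1)c1ccc(OCc2ccccc2)cc1OCc1ccccc1 | intermediate
4 | 1-[2,4-bis(benzyloxy)phenyl]-2-bromoethan-1-one | O=C(CBr)c1ccc(OCc2ccccc2)cc1OCc1ccccc1 | intermediate
5 | {(1R,2R)-3-[4-(benzyloxy)phenyl]cyclopropane-1,2-diyl}bis{[2,4-bis(benzyloxy)phenyl]methanone}, trans-diaroyl | O=C(c5ccc(OCc6ccccc6)cc5OCc5ccccc5)[C@@H]1C(c5ccc(OCc6ccccc6)cc5)[C@H]1C(=O)c5ccc(OCc6ccccc6)cc5OCc5ccccc5 | intermediate
6 | {(2S,3S)-2-[4-(benzyloxy)phenyl]-5-[2,4-bis(benzyloxy)phenyl]-2,3-dihydrofuran-3-yl}[2,4-bis(benzyloxy)phenyl]methanone, 2,3-trans | O=C(c5ccc(OCc6ccccc6)cc5OCc5ccccc5)[C@H]1C=C(c5ccc(OCc6ccccc6)cc5OCc5ccccc5)O[C@@H]1c5ccc(OCc6ccccc6)cc5 | intermediate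
7 | (+)-afzelechin, (2R,3S)-2-(4-hydroxyphenyl)chromane-3,5,7-triol | Oc1cc(O)c2c(c1)O[C@H](c1ccc(O)cc1)[C@@H](O)C2 | starting material
8 | 5,7,4'-tri-O-benzylafzelechin (3-OH free) | c1ccccc1COc1cc(OCc5ccccc5)c2c(c1)O[C@H](c5ccc(OCc6ccccc6)cc5)[C@@H](O)C2 | intermediate
9 | 3,5,7,4'-tetra-O-benzylafzelechin | c1ccccc1COc1cc(OCc5ccccc5)c2c(c1)O[C@H](c5ccc(OCc6ccccc6)cc5)[C@@H](OCc5ccccc5)C2 | intermediate
10 | 8-formyl-3,5,7,4'-tetra-O-benzylafzelechin | c1ccccc1COc1cc(OCc5ccccc5)c2c(c1C=O)O[C@H](c5ccc(OCc6ccccc6)cc5)[C@@H](OCc5ccccc5)C2 | intermediate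
11 | 8-formyl-7-hydroxy-3,5,4'-tri-O-benzylafzelechin | Oc1cc(OCc5ccccc5)c2c(c1C=O)O[C@H](c5ccc(OCc6ccccc6)cc5)[C@@H](OCc5ccccc5)C2 | intermediate
12 | [4-(benzyloxy)phenyl]magnesium bromide | Br[Mg]c1ccc(OCc2ccccc2)cc1 | starting material
13 | 8-{[4-(benzyloxy)phenyl](hydroxy)methyl}-7-hydroxy-3,5,4'-tri-O-benzylafzelechin, carbinol epimers | Oc1cc(OCc5ccccc5)c2c(c1C(O)c5ccc(OCc6ccccc6)cc5)O[C@H](c5ccc(OCc6ccccc6)cc5)[C@@H](OCc5ccccc5)C2 | intermediate
14 | ring A o-quinone methide: C7 carbonyl, exocyclic (E)-C8=CH–(4-benzyloxyphenyl), 3,5,4'-tri-O-benzyl | O=C1C=C(OCc5ccccc5)C2=C(O[C@H](c5ccc(OCc6ccccc6)cc5)[C@@H](OCc5ccccc5)C2)/C1=C\c5ccc(OCc6ccccc6)cc5 | intermediate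
15 | C8-side fused aryl ketal: cis-fused tetrahydrofuro[2,3-b]pyran on O7/C8 of ring A; ketal carbon carries the 2,4-bis(benzyloxy)phenyl group; methine aryl trans to the furan ring carbon | c1(OCc5ccccc5)cc2O[C@]3(c5ccc(OCc6ccccc6)cc5OCc5ccccc5)O[C@H](c5ccc(OCc6ccccc6)cc5)[C@@H](C(=O)c5ccc(OCc6ccccc6)cc5OCc5ccccc5)[C@@H]3[C@@H](c5ccc(OCc6ccccc6)cc5)c2c4O[C@H](c5ccc(OCc6ccccc6)cc5)[C@@H](OCc5ccccc5)Cc14 | intermediate
16 | 3,5,4'-tri-O-benzylafzelechin with free 7-OH, carrying at C8 the (S)-[4-(benzyloxy)phenyl][(2R,3S,4S,5S)-4-[2,4-bis(benzyloxy)benzoyl]-2-[2,4-bis(benzyloxy)phenyl]-5-[4-(benzyloxy)phenyl]oxolan-3-yl]methyl group | Oc1cc(OCc5ccccc5)c2c(c1[C@H](c5ccc(OCc6ccccc6)cc5)[C@H]3[C@H](C(=O)c5ccc(OCc6ccccc6)cc5OCc5ccccc5)[C@@H](c5ccc(OCc6ccccc6)cc5)O[C@H]3c5ccc(OCc6ccccc6)cc5OCc5ccccc5)O[C@H](c5ccc(OCc6ccccc6)cc5)[C@@H](OCc5ccccc5)C2 | intermediate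
17 | 2-phenyl-4-[4-(benzyloxy)phenyl]-4H-1,3,2-benzodioxaborin fused on O7/C6 of 16 | B1(c5ccccc5)Oc2c(C(c5ccc(OCc6ccccc6)cc5)O1)c(OCc5ccccc5)c3c(c2[C@H](c5ccc(OCc6ccccc6)cc5)[C@H]4[C@H](C(=O)c5ccc(OCc6ccccc6)cc5OCc5ccccc5)[C@@H](c5ccc(OCc6ccccc6)cc5)O[C@H]4c5ccc(OCc6ccccc6)cc5OCc5ccccc5)O[C@H](c5ccc(OCc6ccccc6)cc5)[C@@H](OCc5ccccc5)C3 | intermediate
18 | 16 carrying at C6 a [4-(benzyloxy)phenyl](hydroxy)methyl group, carbinol epimers | Oc1c(C(O)c5ccc(OCc6ccccc6)cc5)c(OCc5ccccc5)c2c(c1[C@H](c5ccc(OCc6ccccc6)cc5)[C@H]3[C@H](C(=O)c5ccc(OCc6ccccc6)cc5OCc5ccccc5)[C@@H](c5ccc(OCc6ccccc6)cc5)O[C@H]3c5ccc(OCc6ccccc6)cc5OCc5ccccc5)O[C@H](c5ccc(OCc6ccccc6)cc5)[C@@H](OCc5ccccc5)C2 | intermediate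
19 | ring A o-quinone methide: C7 carbonyl, exocyclic (E)-C6=CH–(4-benzyloxyphenyl), C8 appendage in place | O=C1/C(=C/c5ccc(OCc6ccccc6)cc5)C(OCc5ccccc5)=C2C[C@H](OCc5ccccc5)[C@@H](c5ccc(OCc6ccccc6)cc5)OC2=C1[C@H](c5ccc(OCc6ccccc6)cc5)[C@H]3[C@H](C(=O)c5ccc(OCc6ccccc6)cc5OCc5ccccc5)[C@@H](c5ccc(OCc6ccccc6)cc5)O[C@H]3c5ccc(OCc6ccccc6)cc5OCc5ccccc5 | intermediate
20 | C6-side fused aryl ketal: cis-fused tetrahydrofuro[2,3-b]pyran on O7/C6 of ring A, same relative configuration as 15, C8 appendage in place | c1(OCc5ccccc5)c2[C@H](c5ccc(OCc6ccccc6)cc5)[C@H]3[C@H](C(=O)c5ccc(OCc6ccccc6)cc5OCc5ccccc5)[C@@H](c5ccc(OCc6ccccc6)cc5)O[C@@]3(c5ccc(OCc6ccccc6)cc5OCc5ccccc5)Oc2c([C@H](c5ccc(OCc6ccccc6)cc5)[C@H]7[C@H](C(=O)c5ccc(OCc6ccccc6)cc5OCc5ccccc5)[C@@H](c5ccc(OCc6ccccc6)cc5)O[C@H]7c5ccc(OCc6ccccc6)cc5OCc5ccccc5)c4O[C@H](c5ccc(OCc6ccccc6)cc5)[C@@H](OCc5ccccc5)Cc14 | intermediate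
21 | pentadeca-O-benzyl target: all hydroxyl groups of 22 benzylated except the 7-OH | O=C(c5ccc(OCc6ccccc6)cc5OCc5ccccc5)[C@H]1[C@H]([C@@H](c5ccc(OCc6ccccc6)cc5)c2c(OCc5ccccc5)c3c(c([C@H](c5ccc(OCc6ccccc6)cc5)[C@H]4[C@H](C(=O)c5ccc(OCc6ccccc6)cc5OCc5ccccc5)[C@@H](c5ccc(OCc6ccccc6)cc5)O[C@H]4c5ccc(OCc6ccccc6)cc5OCc5ccccc5)c2O)O[C@H](c5ccc(OCc6ccccc6)cc5)[C@@H](OCc5ccccc5)C3)[C@H](c5ccc(OCc6ccccc6)cc5OCc5ccccc5)O[C@@H]1c5ccc(OCc6ccccc6)cc5 | intermediate
22 | CNP0225367.3 | O=C(c1ccc(O)cc1O)[C@H]1[C@H]([C@@H](c2ccc(O)cc2)c2c(O)c3c(c([C@H](c4ccc(O)cc4)[C@H]4[C@H](C(=O)c5ccc(O)cc5O)[C@@H](c5ccc(O)cc5)O[C@H]4c4ccc(O)cc4O)c2O)O[C@H](c2ccc(O)cc2)[C@@H](O)C3)[C@H](c2ccc(O)cc2O)O[C@@H]1c1ccc(O)cc1 | target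

**Count and risks**

Total step count: 12. Longest linear sequence: 8 steps (steps 5 to 12, from 7).

Steps most likely to fail:

Step 11 (step 9 shares the failure mode). The cycloaddition may lose its topicity at the methine carbon, through a ring-endo or Z-quinone-methide pathway or a stepwise cationic course, and the acid may open the enol ether of 6 before it is trapped. The fallback generates the quinone methide without acid and at low temperature. It sets out from 18: Boc2O and DMAP (cat.) in CH2Cl2 at 0 °C should give the aryl tert-butyl carbonate F1 (acylation at the benzylic oxygen instead would serve equally, since either magnesium salt collapses to the same quinone methide). Treatment of F1 with t-BuMgCl in toluene at −78 °C, then addition of 6 and warming, triggers carbonate migration and 1,4-elimination to 19, which should add 6 in a concerted cycloaddition under neutral conditions. The route is rejoined at 20, which is isolated this time and reduced with Et3SiH and BF3·OEt2 to 21.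

Step 3. The ylide may add sluggishly to the β-aryl enone, the bromoketone may self-condense, and the enantioselectivity may be low.

Step 10. The doubly flanked C6 may not react, and prolonged heating with acid may epimerise C2 of the installed oxolane. The fallback separates the two events and sets out from 16. Magnesium phenoxide-directed ortho-formylation (MgCl2, Et3N, paraformaldehyde, MeCN, 60 °C) should give the 6-formyl-7-hydroxy compound F2. Chemoselective aryl transfer to the aldehyde in the presence of the two ketones, with the aryltitanium reagent made from 12 and ClTi(OiPr)3 (THF, −40 °C), rejoins the route at 18.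

**Further compounds**

F1 | step 11 | 7-O-(tert-butoxycarbonyl) derivative of 18 (aryl tert-butyl carbonate, benzylic OH free) | CC(C)(C)OC(=O)Oc1c(C(O)c5ccc(OCc6ccccc6)cc5)c(OCc5ccccc5)c2c(c1[C@H](c5ccc(OCc6ccccc6)cc5)[C@H]3[C@H](C(=O)c5ccc(OCc6ccccc6)cc5OCc5ccccc5)[C@@H](c5ccc(OCc6ccccc6)cc5)O[C@H]3c5ccc(OCc6ccccc6)cc5OCc5ccccc5)O[C@H](c5ccc(OCc6ccccc6)cc5)[C@@H](OCc5ccccc5)C2
F2 | step 10 | 6-formyl derivative of 16 (7-OH free) | Oc1c(C=O)c(OCc5ccccc5)c2c(c1[C@H](c5ccc(OCc6ccccc6)cc5)[C@H]3[C@H](C(=O)c5ccc(OCc6ccccc6)cc5OCc5ccccc5)[C@@H](c5ccc(OCc6ccccc6)cc5)O[C@H]3c5ccc(OCc6ccccc6)cc5OCc5ccccc5)O[C@H](c5ccc(OCc6ccccc6)cc5)[C@@H](OCc5ccccc5)C2
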